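The leftover struck me first: at 25.0 h the east run still held 26.2% right-handed substrate, with left-handed product flat since 8.00 h. This is the bench as I handed it over.

all flasks: free catalyst 0.5 mol%

|  | left-handed substrate | right-handed substrate | partner | precatalyst | remark | time |
|---|---|---|---|---|---|---|
| north-west | 0.065 M | 0.065 M | 2.5 equiv (fed, over 80 min) | 5 mol% | run made earlier |  |
| north | 0.15 M | 0.15 M | 2.5 equiv (fed, over 80 min) | 5 mol% | run made earlier |  |
| east | 0.097 M | 0.097 M | 2.5 equiv (fed, over 80 min) | 7.5 mol% | run made earlier |  |
| flask | 0.097 M | 0.097 M | 2.50 equiv (fed, over 80 min) | 5 mol% |  | 40 h |

| run | time / h | left-handed product / % | right-handed substrate / % |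
|---|---|---|---|
| north-west | 3.00 | 29.1 | 35.3 |
| north-west | 8.00 | 35.1 | 32.1 |
| north-west | 15.0 | 36.0 | 31.3 |
| north-west | 25.0 | 36.3 | 32.0 |
| north | 6.00 | 62.5 | 18.1 |
| north | 12.0 | 63.1 | 18.2 |
| north | 20.0 | 62.9 | 17.6 |
| north | 25.0 | 63.0 | 17.8 |
| east | 3.00 | 42.6 | 28.1 |
| east | 8.00 | 47.6 | 25.5 |
| east | 15.0 | 47.6 | 25.5 |
| east | 25.0 | 47.5 | 26.2 |

(each reading ± 0.3 percentage points)

- free catalyst is single-handed; left-handed substrate and right-handed substrate are mirror images of each other, charged as a racemate, each of them at the stated concentration
- the numbers in the tables scatter with a standard deviation of 0.3 percentage points
- on the list of suspects stand: partner + free catalyst + right-handed substrate -> free catalyst + right-handed product; left-handed substrate + racemization catalyst <-> right-handed substrate + racemization catalyst; partner + precatalyst -> racemization catalyst + spent reagent; partner + free catalyst + left-handed substrate -> free catalyst + left-handed product; 2 partner -> self-condensation product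

* amount of left-handed product at 40 h, in percent of the left-handed substrate and right-handed substrate together charged
* amount of right-handed substrate at 40 h, in percent of the left-handed substrate and right-handed substrate together charged

The flask held both substrates, free catalyst and precatalyst, with partner feeding in over 80 min. I took racemization as fast and balanced, so [left-handed substrate] = [right-handed substrate]. Both acylations then see one substrate level, and right-handed product should keep a constant ratio to left-handed product. It went unread, but the balance shows it. The north run averaged 62.9% left-handed product and 17.9% of each substrate, which left 1.3 percentage points unaccounted for. That gap per unit of left-handed product I called the leak, 2.03%, the inverse of a selectivity factor near 49.3. It is a rough reading, given a scatter of 0.3 points.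

The forecast said 47.5% and 25.9%, and of the east run it concluded: “extra precatalyst only speeds early racemization and barely changes the endpoint”. On its left-handed product the leak gave me 25.8% right-handed substrate, slightly lower.

The flask gave 47.9% and 25.6%.

    partner + free catalyst + right-handed substrate → free catalyst + right-handed product (k = 6.02 M⁻² min⁻¹)
    left-handed substrate + racemization catalyst ⇌ right-handed substrate + racemization catalyst, rate k2*[racemization catalyst]*[left-handed substrate] forward; the back reaction follows from the equilibrium constant (k = 4320 M⁻¹ min⁻¹)
    partner + precatalyst → racemization catalyst + spent reagent (k = 0.443 M⁻¹ min⁻¹)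
    partner + free catalyst + left-handed substrate → free catalyst + left-handed product (k = 313 M⁻² min⁻¹)
    2 partner → self-condensation product (k = 0.171 M⁻¹ min⁻¹)

Substrate stayed behind because partner went to self-condensation product: without that step, conversion rose from 48.8% to >99.9%. Less partner (0%) remained than right-handed substrate (51%). The leak turned this flask's left-handed product into 25.6% right-handed substrate. The neighbour flask with 6.20 equiv partner made 68.4% left-handed product, from which the leak gave 15.1%, and it held 15.1% right-handed substrate.

The readings stem from a simulated flask with made-up constants.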